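**Assumption:** D‑glyceraldehyde acetonide (made from D‑mannitol) and (Z)‑2‑octen‑1‑ol are bought. The C8 carbinol epimers of 13 are carried together, because C8 is ionised in Step 10 and its configuration is lost.

## Retrosynthetic overview
- Target ⇒ α‑iodination of the 4‑hydroxy‑cyclopentenone 14.
- 14 ⇒ photochemical disrotatory 4π closure (a "photo‑Piancatelli") of the hydroxypentadienyl cation derived from furylcarbinol 13. This is the only ring formed. It makes the C4–C5 bond and sets the quaternary carbinol with OH cis to the C5 side chain.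
- 13 ⇒ 5‑lithio‑2‑[(Z)‑octenyl]furan (12) added to the α‑acetoxy aldehyde 8.
- 8 ⇒ Z‑Wittig on (R)‑glyceraldehyde acetonide (1), which carries the only bought stereocentre, C7. C4 and C5 are then controlled by C7.

## Route

**Step 1**
Reactants: 1 (R)‑2,3‑O‑isopropylideneglyceraldehyde; 2 (4‑carboxybutyl)triphenylphosphonium bromide
Product: 3 (Z)‑6‑[(S)‑2,2‑dimethyl‑1,3‑dioxolan‑4‑yl]hex‑5‑enoic acid
Conditions: 2 (1.6 equiv), KHMDS (3.2 equiv), THF, 0 °C; cool to −78 °C, add 1, warm to rt
Reagents that add atoms: none
Why: A salt‑free non‑stabilised ylide gives the Z‑olefin (Wittig reaction). The α‑alkoxy stereocentre is untouched, and the descriptor changes from R to S only because CIP priorities change.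

**Step 2**
Reactants: 3
Product: 4 methyl (5Z,7S)‑7,8‑dihydroxyoct‑5‑enoate
Conditions: MeOH, AcCl (5 mol %, gives HCl), 0 °C → rt
Reagents that add atoms: methanol, CO
Why: One pot performs Fischer esterification and acetonide methanolysis (transketalisation), and the Z‑olefin and C7 are unaffected.

**Step 3**
Reactants: 4
Product: 5 methyl (5Z,7S)‑7‑hydroxy‑8‑(trityloxy)oct‑5‑enoate
Conditions: TrCl, pyridine, cat. DMAP, CH2Cl2, 0 °C → rt
Reagents that add atoms: trityl chloride, ClC(c1ccccc1)(c1ccccc1)c1ccccc1
Why: The bulky trityl group protects the primary hydroxyl selectively over the allylic secondary one.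

**Step 4**
Reactants: 5
Product: 6 methyl (5Z,7S)‑7‑acetoxy‑8‑(trityloxy)oct‑5‑enoate
Conditions: Ac2O, pyridine, cat. DMAP, CH2Cl2, 0 °C
Reagents that add atoms: acetic anhydride, CC(=O)OC(C)=O
Why: Simple O‑acetylation. It installs the final C7 acetate, with no change at C7.

**Step 5**
Reactants: 6
Product: 7 methyl (5Z,7S)‑7‑acetoxy‑8‑hydroxyoct‑5‑enoate
Conditions: ZnBr2, CH2Cl2/MeOH 9:1, 0 °C, 30 min; quick filtration, crude used at once
Reagents that add atoms: none
Why: Lewis‑acid detritylation is mild and leaves the ester, acetate and Z‑olefin intact. The product is used immediately to avoid 2→1 acyl migration.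

**Step 6**
Reactants: 7
Product: 8 methyl (5Z,7S)‑7‑acetoxy‑8‑oxooct‑5‑enoate
Conditions: Dess–Martin periodinane, NaHCO3, CH2Cl2, 0 °C, 1 h
Reagents that add atoms: none
Why: Buffered Dess–Martin oxidation (DMP) of the primary alcohol gives the α‑acetoxy aldehyde without epimerising C7.

**Step 7**
Reactants: 9 (Z)‑oct‑2‑en‑1‑ol
Product: 10 (Z)‑1‑bromooct‑2‑ene
Conditions: PPh3, CBr4, CH2Cl2, 0 °C
Reagents that add atoms: carbon tetrabromide, BrC(Br)(Br)Br
Why: Appel reaction, an SN2 substitution at the primary carbon that retains the Z geometry.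

**Step 8**
Reactants: 11 furan; 10
Product: 12 2‑[(Z)‑oct‑2‑en‑1‑yl]furan
Conditions: 11, n‑BuLi, THF, −20 °C; then 10, DMPU, −78 °C → rt
Reagents that add atoms: none
Why: SN2 alkylation of 2‑lithiofuran with the allylic bromide attaches the future C4 side chain.

**Step 9**
Reactants: 12; 8
Product: 13 methyl (5Z,7S)‑7‑acetoxy‑8‑hydroxy‑8‑{5‑[(Z)‑oct‑2‑en‑1‑yl]furan‑2‑yl}oct‑5‑enoate (C8 epimers)
Conditions: 12, n‑BuLi, THF, −20 → 0 °C; then anhydrous CeCl3, −78 °C; add 8, −78 °C, 1 h; aq. NH4Cl
Reagents that add atoms: none
Why: The organocerium reagent adds chemoselectively to the aldehyde in the presence of the ester and acetate (1,2‑addition). The new C8 carbinol centre is irrelevant because it is ionised in the next step.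

**Step 10**
Reactants: 13
Product: 14 methyl (5Z,7S)‑7‑acetoxy‑7‑{(1R)…} cyclopentenone, i.e. the 4‑hydroxy‑4‑[(Z)‑octenyl]‑5‑substituted cyclopent‑2‑enone written in the list below
Conditions: Dy(OTf)3 (10 mol %), MeCN/H2O 9:1 (0.01 M), −10 °C, 405 nm LEDs, N2, 24 h
Reagents that add atoms: water, O (its OH ends up at C4; the C8 hydroxyl leaves as water)
Why: Acid ionises the furylcarbinol, water opens the furan to the hydroxypentadienyl cation, and photochemical 4π‑electrocyclisation closes the ring, making the C4–C5 bond and the quaternary carbinol in one step. The stereochemistry follows from orbital symmetry: photochemical closure is disrotatory, whereas the thermal Piancatelli closure is conrotatory and gives trans. From the same cation geometry the disrotatory mode places C4–OH cis to the C5 side chain, and the Z‑octenyl group trans to it, as in the target. The bought C7 centre selects between the two disrotatory senses through A(1,3)‑strain minimisation in the reactive conformer, which sets C4 and C5 absolutely.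
Proposed new method: ring‑opening and hydration of furylcarbinols is fast at −10 °C, but thermal conrotatory closure of the 2‑hydroxypentadienyl cation is the slow step, so the open cation accumulates and can absorb visible or near‑UV light (about 350–420 nm). Excitation to the π,π* state switches the allowed closure from conrotatory to disrotatory. The closest known reactions are the thermal Piancatelli rearrangement and the photochemical disrotatory cyclisation of pentadienyl cations. Neither has been applied to hydroxypentadienyl cations from furylcarbinols, and remote 1,2‑induction by C7 is untested.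

**Step 11**
Reactants: 14
Product: 15 target, 7‑acetoxy‑7,8‑dihydroiodovulone I
Conditions: I2 (1.5 equiv), pyridine/CH2Cl2 1:1, 0 °C → rt, dark, 3 h
Reagents that add atoms: iodine, II
Why: Johnson α‑iodination proceeds by pyridine conjugate addition, α‑iodination and elimination, which selectively iodinates C2 of the enone. The stereocentres are not touched, and the tertiary OH is not acylated or affected.

## Compound list
1 | (R)‑2,3‑O‑isopropylideneglyceraldehyde | CC1(C)OC[C@@H](O1)C=O | starting material
2 | (4‑carboxybutyl)triphenylphosphonium bromide | OC(=O)CCCC[P+](c1ccccc1)(c1ccccc1)c1ccccc1.[Br-] | starting material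
3 | (Z)‑6‑[(S)‑2,2‑dimethyl‑1,3‑dioxolan‑4‑yl]hex‑5‑enoic acid | CC1(C)OC[C@@H](O1)/C=C\CCCC(=O)O | intermediate
4 | methyl (5Z,7S)‑7,8‑dihydroxyoct‑5‑enoate | COC(=O)CCC/C=C\[C@H](O)CO | intermediate
5 | methyl (5Z,7S)‑7‑hydroxy‑8‑(trityloxy)oct‑5‑enoate | COC(=O)CCC/C=C\[C@H](O)COC(c1ccccc1)(c1ccccc1)c1ccccc1 | intermediate
6 | methyl (5Z,7S)‑7‑acetoxy‑8‑(trityloxy)oct‑5‑enoate | COC(=O)CCC/C=C\[C@H](OC(C)=O)COC(c1ccccc1)(c1ccccc1)c1ccccc1 | intermediate
7 | methyl (5Z,7S)‑7‑acetoxy‑8‑hydroxyoct‑5‑enoate | COC(=O)CCC/C=C\[C@H](OC(C)=O)CO | intermediate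
8 | methyl (5Z,7S)‑7‑acetoxy‑8‑oxooct‑5‑enoate | COC(=O)CCC/C=C\[C@H](OC(C)=O)C=O | intermediate
9 | (Z)‑oct‑2‑en‑1‑ol | CCCCC/C=C\CO | starting material
10 | (Z)‑1‑bromooct‑2‑ene | CCCCC/C=C\CBr | intermediate
11 | furan | c1ccoc1 | starting material
12 | 2‑[(Z)‑oct‑2‑en‑1‑yl]furan | CCCCC/C=C\Cc1ccco1 | intermediate
13 | furylcarbinol (C8 epimeric mixture) | COC(=O)CCC/C=C\[C@H](OC(C)=O)C(O)c1ccc(C/C=C\CCCCC)o1 | intermediate
14 | 4‑hydroxy‑4‑[(Z)‑octenyl]‑5‑[(S)‑acetoxy‑(Z)‑alkenyl]cyclopent‑2‑enone | CCCCC/C=C\C[C@@]1(O)C=CC(=O)[C@@H]1[C@H](/C=C\CCCC(=O)OC)OC(C)=O | intermediate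
15 | 7‑acetoxy‑7,8‑dihydroiodovulone I | CCCCC/C=C\C[C@@]1(O)C=C(I)C(=O)[C@@H]1[C@H](/C=C\CCCC(=O)OC)OC(C)=O | target

## Totals
Total steps: 11. Longest linear sequence: 9 steps (1 → 3 → 4 → 5 → 6 → 7 → 8 → 13 → 14 → 15, counting Steps 1–6, 9, 10, 11).

## Three steps most likely to fail
1. **Step 10 (proposed new photo‑Piancatelli).** Thermal closure or E/Z photoisomerisation may compete, and C7 may induce poor diastereoselectivity. Fallback: run the known thermal Piancatelli on 13 (Dy(OTf)3, MeCN/H2O, 80 °C). This gives the 4,5‑trans isomer. Then epimerise C5 with mild base or alumina toward the thermodynamically preferred isomer (Z‑octenyl trans to the C5 chain, OH cis), and separate diastereomers.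
2. **Step 9 (addition to the α‑acetoxy aldehyde 8).** Risks are acyl migration to the new C8 alkoxide, epimerisation of 8, and attack on the acetate or ester. Fallback: change the C7 protecting group. Use TBSCl in place of Ac2O in Step 4, carry the C7‑OTBS aldehyde through the addition and photocyclisation, then remove the silyl group (HF·pyridine) and acetylate C7‑OH selectively over the tertiary C4‑OH (Ac2O, DMAP). This adds 2 steps.
3. **Step 11 (iodination).** I2 can isomerise the Z‑olefins, and pyridine can eliminate the β‑acetoxy group. Fallback: use Sha–Huang iodination (I2/TMSN3, via IN3 addition–elimination) in the dark, which avoids pyridine‑mediated enolisation.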